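The methylene bridge is cut last, which leaves an acylphloroglucinol Mannich base and 5,7-dihydroxy-2,2,6-trimethylchroman-4-one. Everything rests on closing the dihydropyranone ring at C2–C3. C2 carries only ring oxygen O1 and two methyl groups, so the O1–C2(CH3)2 unit is an aryl isopropyl ether in disguise. O1 is also the only phenolic oxygen para to the C6 methyl group. A rhodium carbenoid raised at C3 from a diazomethyl ketone inserts into the oxygen-activated methine C–H of the ortho isopropoxy group. One operation closes the ring and creates the quaternary carbon. The precursor is an open-chain 2-diazoacetophenone in which a second isopropyl ether acts as protecting group.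

Key step: step 5

Remark: the target contains no stereocentre and no other stereogenic element. It is achiral, so no step needs stereocontrol.

**Step 1**
Reactants: 1 2-methylphloroglucinol; 2 acetyl chloride
Product: 3 1-(2,4,6-trihydroxy-3-methylphenyl)ethan-1-one
Conditions: AcCl (1.1 equiv), AlCl3 (4 equiv), CH2Cl2/MeNO2, 0 to 40 °C; aq. HCl
Reagents that add atoms: acetyl chloride (2), CC(=O)Cl
Why: Friedel–Crafts acylation of a very electron-rich arene; the two free ring positions of 1 are equivalent by symmetry, so one regioisomer should form, and the acyl group deactivates the ring against a second acylation.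

**Step 2**
Reactants: 3 1-(2,4,6-trihydroxy-3-methylphenyl)ethan-1-one; 4 2-bromopropane
Product: 5 1-[2-hydroxy-3-methyl-4,6-di(propan-2-yloxy)phenyl]ethan-1-one
Conditions: iPrBr (2.5 equiv), K2CO3 (2.5 equiv), DMF, 50 °C
Reagents that add atoms: 2-bromopropane (4), CC(C)Br
Why: Williamson ether synthesis under substrate control: the unchelated, most acidic 4-OH reacts first, and of the two ortho hydroxy groups the 6-OH next to the ring C–H should be alkylated by the bulky secondary bromide, whereas the 2-OH is shielded by the 3-methyl group and held in the hydrogen bond to the acetyl oxygen, in line with the known partial O-alkylation pattern of C-methylphloracetophenone.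

**Step 3**
Reactants: 5 1-[2-hydroxy-3-methyl-4,6-di(propan-2-yloxy)phenyl]ethan-1-one; 6 iodomethane
Product: 7 1-[2-methoxy-3-methyl-4,6-di(propan-2-yloxy)phenyl]ethan-1-one
Conditions: MeI (3 equiv), K2CO3, DMF, 45 °C
Reagents that add atoms: iodomethane (6), CI
Why: Williamson methylation with a small electrophile in excess overcomes the hydrogen bond of the last phenol, and the methyl ether offers the later carbenoid only unreactive primary C–H bonds.

**Step 4**
Reactants: 7 1-[2-methoxy-3-methyl-4,6-di(propan-2-yloxy)phenyl]ethan-1-one; 8 2,2,2-trifluoroethyl trifluoroacetate; 9 4-acetamidobenzenesulfonyl azide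
Product: 11 2-diazo-1-[2-methoxy-3-methyl-4,6-di(propan-2-yloxy)phenyl]ethan-1-one, via trifluoroacetyl diketone 10 (not isolated)
Conditions: LiHMDS, THF, −78 °C; CF3CO2CH2CF3; dil. HCl; crude, then p-ABSA, Et3N, H2O (1 equiv), MeCN, rt
Reagents that add atoms: 4-acetamidobenzenesulfonyl azide (9), CC(=O)Nc1ccc(cc1)S(=O)(=O)N=[N+]=[N-]; 2,2,2-trifluoroethyl trifluoroacetate (8), O=C(OCC(F)(F)F)C(F)(F)F (its atoms stay only in 10)
Why: Detrifluoroacetylative variant of the Regitz diazo transfer: Claisen-type trifluoroacetylation of the lithium enolate activates the methyl ketone as 1,3-diketone 10, which takes up the diazo group from the sulfonyl azide and loses the trifluoroacetyl group as the N-sulfonyl amide.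

**Step 5**
Reactants: 11 2-diazo-1-[2-methoxy-3-methyl-4,6-di(propan-2-yloxy)phenyl]ethan-1-one
Product: 13 5-methoxy-2,2,6-trimethyl-7-(propan-2-yloxy)chroman-4-one, via rhodium carbenoid 12 (not isolated)
Conditions: Rh2(OAc)4 (1 mol %), CH2Cl2, reflux, slow addition of 11 by syringe pump
Reagents that add atoms: none
Why: Rh2(OAc)4 expels N2 from 11 to give the electrophilic carbenoid 12 at the future C3, which inserts through a concerted, hydride-transfer-like three-centre transition state into the methine C–H of the ortho isopropoxy group, forming C2–C3 and releasing the catalyst. The closest known reaction type is the rhodium(II)-catalysed intramolecular C–H insertion of 2-alkoxyaryl α-diazoketones, which gives chroman-4-ones. The six-membered dihydropyranone closes by 1,6-insertion, because the usual 1,5-position is the ether oxygen itself and carries no C–H bond, while that oxygen activates the adjacent C–H. No stereocentre arises, since C2 ends up with two methyl groups. The step needs site selectivity among three ether groups: the tertiary α-oxygen C–H is electronically the most activated, the primary C–H bonds of the other ortho group (OCH3) are far less reactive, and the 4-isopropoxy group cannot reach the carbenoid. Attack of the weakly basic aryl ether oxygens (oxonium ylide formation) is reversible and is disfavoured with rhodium carboxylates relative to copper catalysts, and slow addition suppresses carbene dimerisation.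

**Step 6**
Reactants: 13 5-methoxy-2,2,6-trimethyl-7-(propan-2-yloxy)chroman-4-one
Product: 14 5,7-dihydroxy-2,2,6-trimethylchroman-4-one
Conditions: BCl3 (4 equiv), CH2Cl2, −78 °C to rt; H2O
Reagents that add atoms: none
Why: Lewis-acid dealkylation of aryl ethers: BCl3 chelated between the C4 carbonyl and O5 removes the peri methyl group and cleaves the secondary isopropyl ether by an SN1-like path, while ring oxygen O1, held in plane and conjugated with the ketone, should not ionise.

**Step 7**
Reactants: 1 2-methylphloroglucinol; 15 isobutyryl chloride
Product: 16 2-methyl-1-(2,4,6-trihydroxy-3-methylphenyl)propan-1-one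
Conditions: iPrCOCl (1.1 equiv), AlCl3 (4 equiv), CH2Cl2/MeNO2, 0 to 45 °C; aq. HCl
Reagents that add atoms: isobutyryl chloride (15), CC(C)C(=O)Cl
Why: Friedel–Crafts acylation at one of the two symmetry-equivalent free positions of 1, as in step 1.

**Step 8**
Reactants: 16 2-methyl-1-(2,4,6-trihydroxy-3-methylphenyl)propan-1-one; 17 bis(dimethylamino)methane
Product: 18 1-{3-[(dimethylamino)methyl]-2,4,6-trihydroxy-5-methylphenyl}-2-methylpropan-1-one
Conditions: CH2(NMe2)2 (1.1 equiv), THF, 0 °C to rt
Reagents that add atoms: bis(dimethylamino)methane (17), CN(C)CN(C)C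
Why: Mannich reaction: the acidic acylphloroglucinol protonates the aminal to the methyleneiminium ion, which is taken up by the only free ring carbon, and the absence of free formaldehyde should keep symmetrical methylene dimers from forming.

**Step 9**
Reactants: 18 1-{3-[(dimethylamino)methyl]-2,4,6-trihydroxy-5-methylphenyl}-2-methylpropan-1-one; 14 5,7-dihydroxy-2,2,6-trimethylchroman-4-one
Product: 20 5,7-dihydroxy-2,2,6-trimethyl-8-{[2,4,6-trihydroxy-3-methyl-5-(2-methylpropanoyl)phenyl]methyl}chroman-4-one (CNP0186856.0), via ortho-quinone methide 19 (not isolated)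
Conditions: toluene/AcOH (10:1), 80 °C
Reagents that add atoms: none
Why: Acid-buffered thermal loss of dimethylamine from the ortho-hydroxybenzylamine gives ortho-quinone methide 19, and Michael-type Friedel–Crafts attack by C8, the only free ring position of 14, followed by rearomatisation should give the unsymmetrical diarylmethane, the acetic acid binding the amine so that it cannot open the pyranone ring.

**Compound list**
1 | 2-methylphloroglucinol (2-methylbenzene-1,3,5-triol) | Cc1c(O)cc(O)cc1O | starting material
2 | acetyl chloride | CC(=O)Cl | starting material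
3 | 1-(2,4,6-trihydroxy-3-methylphenyl)ethan-1-one | CC(=O)c1c(O)cc(O)c(C)c1O | intermediate
4 | 2-bromopropane | CC(C)Br | starting material
5 | 1-[2-hydroxy-3-methyl-4,6-di(propan-2-yloxy)phenyl]ethan-1-one | CC(=O)c1c(OC(C)C)cc(OC(C)C)c(C)c1O | intermediate
6 | iodomethane | CI | starting material
7 | 1-[2-methoxy-3-methyl-4,6-di(propan-2-yloxy)phenyl]ethan-1-one | CC(=O)c1c(OC(C)C)cc(OC(C)C)c(C)c1OC | intermediate
8 | 2,2,2-trifluoroethyl trifluoroacetate | O=C(OCC(F)(F)F)C(F)(F)F | starting material
9 | 4-acetamidobenzenesulfonyl azide (p-ABSA) | CC(=O)Nc1ccc(cc1)S(=O)(=O)N=[N+]=[N-] | starting material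
10 | 4,4,4-trifluoro-1-[2-methoxy-3-methyl-4,6-di(propan-2-yloxy)phenyl]butane-1,3-dione (not isolated) | O=C(CC(=O)C(F)(F)F)c1c(OC(C)C)cc(OC(C)C)c(C)c1OC | intermediate
11 | 2-diazo-1-[2-methoxy-3-methyl-4,6-di(propan-2-yloxy)phenyl]ethan-1-one | [N-]=[N+]=CC(=O)c1c(OC(C)C)cc(OC(C)C)c(C)c1OC | intermediate
12 | rhodium carbenoid of 11 (not isolated; the Rh2(OAc)4 core is abbreviated to one Rh atom) | [Rh]=CC(=O)c1c(OC(C)C)cc(OC(C)C)c(C)c1OC | intermediate
13 | 5-methoxy-2,2,6-trimethyl-7-(propan-2-yloxy)chroman-4-one | COc1c(C)c(OC(C)C)cc2OC(C)(C)CC(=O)c12 | intermediate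
14 | 5,7-dihydroxy-2,2,6-trimethylchroman-4-one | Cc1c(O)cc2OC(C)(C)CC(=O)c2c1O | intermediate
15 | isobutyryl chloride | CC(C)C(=O)Cl | starting material
16 | 2-methyl-1-(2,4,6-trihydroxy-3-methylphenyl)propan-1-one | CC(C)C(=O)c1c(O)cc(O)c(C)c1O | intermediate
17 | bis(dimethylamino)methane | CN(C)CN(C)C | starting material
18 | 1-{3-[(dimethylamino)methyl]-2,4,6-trihydroxy-5-methylphenyl}-2-methylpropan-1-one | CC(C)C(=O)c1c(O)c(C)c(O)c(CN(C)C)c1O | intermediate
19 | 3,5-dihydroxy-2-methyl-6-methylidene-4-(2-methylpropanoyl)cyclohexa-2,4-dien-1-one (ortho-quinone methide, not isolated) | C=C1C(=O)C(C)=C(O)C(C(=O)C(C)C)=C1O | intermediate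
20 | 5,7-dihydroxy-2,2,6-trimethyl-8-{[2,4,6-trihydroxy-3-methyl-5-(2-methylpropanoyl)phenyl]methyl}chroman-4-one (achiral) | Cc1c(O)c(Cc2c(O)c(C)c(O)c3c2OC(C)(C)CC3=O)c(O)c(C(=O)C(C)C)c1O | target

Total step count: 9. Longest linear sequence: 7 (steps 1–6 and 9).

**Steps most likely to fail**

Step 5. The carbenoid may be captured by an ether oxygen (oxonium ylide formation followed by loss of propene or a 1,2-shift), or it may dimerise faster than it inserts. In the fallback the ring is closed at O1–C2 instead.
- The fallback sets out from 1. Friedel–Crafts acylation with 3-methylbut-2-enoic acid in MeSO3H/P2O5 at 70 °C should give 1-(2,4,6-trihydroxy-3-methylphenyl)-3-methylbut-2-en-1-one F1.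
- F1 should cyclise in the same flask by oxa-Michael addition and come back to the route at 14.
- Both ortho hydroxy groups compete in this ring closure, so the regiocontrol of the main route is lost and a chromatographic separation is needed. Steps 1–6 are then not required.

Step 2. Discrimination between the two ortho hydroxy groups may be poor, or alkylation may run on to the third phenol. The fallback protects all three phenols and releases one.
- It sets out from 3. Exhaustive alkylation with excess 4 (Cs2CO3, DMF, 80 °C) should give 1-[3-methyl-2,4,6-tri(propan-2-yloxy)phenyl]ethan-1-one F2.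
- One equivalent of BCl3 in CH2Cl2 at −78 °C should then effect a carbonyl-chelated mono-dealkylation.
- The cleavage should occur at the 2-O-isopropyl group, which is flanked on both sides, twisted out of conjugation and therefore the most basic. The sequence comes back to the route at 5.

Step 9. Loss of the amine may be slow. The benzylic unit may be exchanged by ipso attack, which would lead to symmetrical dimers. The pyranone ring may also open and reclose under the influence of the amine. The fallback exchanges the roles of the two halves.
- It sets out from 14. Reaction with 17 in THF should give 8-[(dimethylamino)methyl]-5,7-dihydroxy-2,2,6-trimethylchroman-4-one F3.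
- Warming F3 with 16 in toluene/AcOH should release the chromanone ortho-quinone methide 5-hydroxy-2,2,6-trimethyl-8-methylidene-2,3-dihydrochromene-4,7-dione F4.
- F4 is attacked by the only free ring carbon of 16, and the sequence comes back to the route at 20.

**Further compounds**
F1 | step 5 | 1-(2,4,6-trihydroxy-3-methylphenyl)-3-methylbut-2-en-1-one | CC(C)=CC(=O)c1c(O)cc(O)c(C)c1O
F2 | step 2 | 1-[3-methyl-2,4,6-tri(propan-2-yloxy)phenyl]ethan-1-one | CC(=O)c1c(OC(C)C)cc(OC(C)C)c(C)c1OC(C)C
F3 | step 9 | 8-[(dimethylamino)methyl]-5,7-dihydroxy-2,2,6-trimethylchroman-4-one | CN(C)Cc1c(O)c(C)c(O)c2C(=O)CC(C)(C)Oc12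
F4 | step 9 | 5-hydroxy-2,2,6-trimethyl-8-methylidene-2,3-dihydrochromene-4,7-dione | C=C1C(=O)C(C)=C(O)C2=C1OC(C)(C)CC2=O
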